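What is left over in the elm run at 15.0 h? Substrate 20 % and other conformer 13 %, together 33.0 %; the alder run leaves 40.0 %.

| setting | elm | alder | flask |
|---|---|---|---|
| substrate | 0.067 M | 0.15 M | 0.10 M |
| gas | 10 mM (held) | 10 mM (held) | 10 mM (held) |
| remark | run made earlier | run made earlier |  |
| time |  |  | 15 h |

| run | time / h | isomer of the product B / % | other conformer / % | target / % | substrate / % | isomer of the product A / % |
|---|---|---|---|---|---|---|
| elm | 4.00 | 3 | 30 | 9 | 49 | 7 |
| elm | 8.00 | 5 | 23 | 15 | 34 | 18 |
| elm | 12.0 | 10 | 17 | 16 | 26 | 24 |
| elm | 15.0 | 15 | 13 | 21 | 20 | 32 |
| alder | 2.00 | 1 | 23 | 7 | 66 | 4 |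
| alder | 5.00 | 7 | 27 | 15 | 51 | 10 |
| alder | 10.0 | 9 | 19 | 18 | 30 | 18 |
| alder | 15.0 | 13 | 16 | 20 | 24 | 32 |

(each reading ± 2 percentage points)

- at the start none of reagent is dissolved
- steps that have been proposed: substrate <-> other conformer; substrate + reagent -> target; reagent + other conformer -> isomer of the product A; gas <-> reagent; target <-> isomer of the product B

- the species in which most of what was charged as substrate, at 15 h sits (isomer of the product A / target / isomer of the product B / other conformer / substrate)
- the largest share itself, whichever of these holds it, in percent of the substrate charged

Why add the two? The proposed steps let them pass into each other, so on the board I draw them as one pool. Treating its decay as first order, the mean leftover gives 10.3 h, the time in which substrate and other conformer together halve, the pool half-life.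

But the charges differ: does one half-life serve both runs? That is the weak spot. The two leftovers differ by 7 percentage points, with a scatter of 2 points on each reading, and I take the pool as pseudo-first-order as a working assumption.

And the flask? Its charge of 0.10 M lies between those of the two runs. At 15 h it stands 1.46 half-lives in, so I count 36.5 % still in the pool. Isomer of the product A takes 48.1 % of the products read in the two runs at 15.0 h, so my own figure for it in the flask is 30.6 %.

The forecast says isomer of the product A at 31 %, on this ground: “Percentages should therefore not depend on charge”.

The flask gives isomer of the product A at 30.7 %, with target at 21.5 %, so the forecast stands on both counts.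

    substrate ⇌ other conformer (K = 0.650, k = 0.00463 min⁻¹)
    substrate + reagent → target (k = 0.107 M⁻¹ min⁻¹)
    reagent + other conformer → isomer of the product A (k = 0.188 M⁻¹ min⁻¹)
    gas ⇌ reagent, rate k4*(csat - [reagent]) (kL = 0.0607 min⁻¹)
    target ⇌ isomer of the product B (K = 0.640, k = 0.00719 min⁻¹)

In the flask at 15.0 h, substrate 21.7 % and other conformer 13.2 % make 34.9 % in the pool, against the 36.5 % counted. In the flask, their own step alone, both ways together, relaxes the two forms with a half-life of 0.983 h, which is shorter than the pool half-life of 10.3 h. An earlier reading changes the answer: the same flask read at 4.0 h is 0.388 half-lives in, which counts 76.4 % in the pool against 78.3 % simulated, and there substrate holds most at 50.2 %, with isomer of the product A at 8.37 %.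

(Readings and results were generated by integration from invented constants, noise included.)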